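**Retrosynthetic overview**
1. Feature: each half of the target holds the naringenin array O1–C2(H)(4-hydroxyphenyl)–C3 fused to an oxygenated arene (C3a–C7a in unit A, the styryl-bearing dihydrobenzofuran; C3a'–C7a' in unit B). C2 and C2' are both S, as in (2S)-naringenin, and the flavanone differs only in keeping its carbonyl carbon inside the ring.
2. Last bonds: eight O–Me cleavages, preceded by the C6–CH= bond of unit A, made by Heck coupling of the C6 triflate (the old 7-oxygen of naringenin) with 2,4-dimethoxystyrene.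
3. C3(A)–C6'(B): nickel decarboxylative arylation of the C3 redox-active ester of unit A with the C6' boronic acid of unit B. The C3'–aryl bond of unit B is made the same way with 3,5-dimethoxyphenylboronic acid, followed by OBn → OH → OTf → B(OH)2 at C6'.
4. Both partners come from one ester, made by iodine(III) ring contraction of 7-O-benzyl-4',5-di-O-methylnaringenin: arene carbon C4a shifts from C4 to C3 and C4 leaves the ring as CO2Me.
5. Ring order: the dihydrofuran ring is formed once (step 3) and the batch is split. One part becomes unit B (steps 6–9), the other unit A (step 10). All benzene rings are bought.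

Key step: step 3

Assumption: commercial (2S)-naringenin is used at an enantiomeric purity checked by chiral HPLC, and crystalline 3 or 6 serve for upgrading if needed.

Step 1
Reactants: 1 (2S)-naringenin
Product: 2 (2S)-7-O-benzylnaringenin
Conditions: BnOH (1.05 equiv), PPh3, DIAD, THF, 0 °C to rt
Reagents that add atoms: benzyl alcohol, OCc1ccccc1
Why: Mitsunobu etherification alkylates the most acidic phenol first, which in naringenin is the 7-OH (para to the carbonyl and not chelated), and the absence of carbonate or hydroxide base keeps the retro-oxa-Michael opening to the chalcone, and with it racemisation of C2, closed.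

Step 2
Reactants: 2 (2S)-7-O-benzylnaringenin
Product: 3 (2S)-7-O-benzyl-4',5-di-O-methylnaringenin
Conditions: MeOH (excess), PPh3 (3 equiv), DIAD (3 equiv), THF, 0 °C to rt
Reagents that add atoms: methanol, CO
Why: A second Mitsunobu etherification caps the 4'-OH and then the hydrogen-bonded 5-OH, a position known to be alkylated under these conditions once the other two oxygens are blocked, again without a base able to open the pyranone.

Step 3
Reactants: 3 (2S)-7-O-benzyl-4',5-di-O-methylnaringenin
Product: 6 methyl (2S,3S)-6-benzyloxy-4-methoxy-2-(4-methoxyphenyl)-2,3-dihydrobenzofuran-3-carboxylate (2,3-trans), via methyl enol ether 4 (not isolated), via trans-3-iodanyl dimethyl ketal 5 (not isolated)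
Conditions: HC(OMe)3, H2SO4 (cat.), rt; then PhI(OAc)2 (1.2 equiv), 0 °C to rt, short contact time
Reagents that add atoms: trimethyl orthoformate, COC(OC)OC
Why: Acid and orthoformate convert the ketone into the methyl enol ether 4, iodine(III) then adds to C3 on the face opposite the equatorial C2 aryl group while methanol caps C4, giving the trans-diequatorial iodanyl ketal 5. In 5 the ring bond C4–C4a is antiperiplanar to the equatorial C3–I bond, so arene carbon C4a moves from C4 to C3 as iodobenzene leaves, and the dimethoxycarbenium ion left at the old C4 loses one methyl group to acetate and becomes the exocyclic methyl ester. The closest known reaction is of exactly this type, the iodine(III)- or thallium(III)-mediated oxidative ring contraction of flavanones in trimethyl orthoformate to methyl trans-2-aryl-2,3-dihydrobenzofuran-3-carboxylates. The five-membered ring O1–C2–C3–C3a–C7a is closed by a 1,2-aryl shift (contraction of the pyranone, C3–C3a being made as C4–C4a breaks), not by cyclisation of an open chain. C3 is set by inversion at the iodine-bearing carbon, which places the ester trans to the C2 aryl group (3S) and coincides with the thermodynamic isomer reachable by ester enolisation, while C2 stays S because none of its bonds is broken. The step needs the C4a shift to win over the C2-aryl shift (isoflavone), loss of H-2/H-3 (flavone) and attack of iodine(III) at C6/C8 of the arene; this is secured by the push of two ketal oxygens at C4, the three oxygen donors ortho/para to C4a, the missing antiperiplanar alignment between the C2–aryl bond and an equatorial C3–I bond, and the pre-formation of 4 before the oxidant is added.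

Step 4
Reactants: 6 methyl (2S,3S)-6-benzyloxy-4-methoxy-2-(4-methoxyphenyl)-2,3-dihydrobenzofuran-3-carboxylate
Product: 8 (2S,3S)-6-benzyloxy-4-methoxy-2-(4-methoxyphenyl)-2,3-dihydrobenzofuran-3-carboxylic acid, via lithium carboxylate 7 (not isolated)
Conditions: LiOH·H2O, THF/MeOH/H2O, rt; then 1 M HCl
Reagents that add atoms: lithium hydroxide, [Li+].[OH-]
Why: In this ester saponification any enolisation at C3 only returns the more stable trans isomer, and β-elimination of O1 is slow because the C2–O1 bond lies near the nodal plane of the C3 enolate in the five-membered ring (reverse of a 5-endo-trig closure) and the 4-methoxyphenyl group cannot form a quinone methide.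

Step 5
Reactants: 8 (2S,3S)-6-benzyloxy-4-methoxy-2-(4-methoxyphenyl)-2,3-dihydrobenzofuran-3-carboxylic acid
Product: 9 4,5,6,7-tetrachloro-1,3-dioxoisoindolin-2-yl (2S,3S)-6-benzyloxy-4-methoxy-2-(4-methoxyphenyl)-2,3-dihydrobenzofuran-3-carboxylate
Conditions: N-hydroxytetrachlorophthalimide, DIC, DMAP (cat.), CH2Cl2, rt; short silica plug
Reagents that add atoms: N-hydroxytetrachlorophthalimide, ON1C(=O)c2c(Cl)c(Cl)c(Cl)c(Cl)c2C1=O
Why: Carbodiimide (Steglich-type) esterification gives the redox-active ester, whose C3 configuration is of no consequence because that centre becomes a radical in the following couplings.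

Step 6
Reactants: 9 tetrachlorophthalimidyl ester of the dihydrobenzofuran-3-carboxylic acid; 10 3,5-dimethoxyphenylboronic acid
Product: 11 (2S,3S)-6-benzyloxy-3-(3,5-dimethoxyphenyl)-4-methoxy-2-(4-methoxyphenyl)-2,3-dihydrobenzofuran (2,3-trans)
Conditions: 10 (3 equiv), NiCl2·6H2O (20 mol %), bathophenanthroline (22 mol %), Et3N, 1,4-dioxane/DMF 10:1, 75 °C
Reagents that add atoms: none
Why: In this nickel-catalysed decarboxylative Suzuki-type arylation of a redox-active ester, single-electron reduction releases CO2 and a planar benzylic C3 radical (its SOMO is orthogonal to the ring C2–O1 bond, so β-scission is slow), and aryl–nickel captures it and eliminates on the face away from the C2 aryl group, which re-sets this centre (C3' of the target) as trans, 3S.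

Step 7
Reactants: 11 (2S,3S)-6-benzyloxy-3-(3,5-dimethoxyphenyl)-4-methoxy-2-(4-methoxyphenyl)-2,3-dihydrobenzofuran
Product: 12 (2S,3S)-3-(3,5-dimethoxyphenyl)-4-methoxy-2-(4-methoxyphenyl)-2,3-dihydrobenzofuran-6-ol
Conditions: H2 (1 atm), 10 % Pd/C, EtOAc/MeOH, rt, stopped at full conversion
Reagents that add atoms: none
Why: Catalytic hydrogenolysis removes the primary O-benzyl group much faster than it touches the hindered secondary C2–O1 ring ether, the methyl ethers are inert and no alkene is present yet.

Step 8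
Reactants: 12 (2S,3S)-3-(3,5-dimethoxyphenyl)-4-methoxy-2-(4-methoxyphenyl)-2,3-dihydrobenzofuran-6-ol
Product: 13 (2S,3S)-3-(3,5-dimethoxyphenyl)-4-methoxy-2-(4-methoxyphenyl)-2,3-dihydrobenzofuran-6-yl trifluoromethanesulfonate
Conditions: PhNTf2, Et3N, DMAP (cat.), CH2Cl2, rt
Reagents that add atoms: N-phenylbis(trifluoromethanesulfonimide), O=S(=O)(N(c1ccccc1)S(=O)(=O)C(F)(F)F)C(F)(F)F
Why: Phenol triflation with N-phenyltriflimide and an amine base is mild and leaves both stereocentres, which carry no acidic hydrogen, untouched.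

Step 9
Reactants: 13 unit-B C6 triflate
Product: 14 [(2S,3S)-3-(3,5-dimethoxyphenyl)-4-methoxy-2-(4-methoxyphenyl)-2,3-dihydrobenzofuran-6-yl]boronic acid
Conditions: B2(OH)4, XPhos Pd G2 (cat.), XPhos, KOAc, EtOH, 80 °C
Reagents that add atoms: tetrahydroxydiboron, OB(O)B(O)O
Why: Miyaura-type palladium-catalysed borylation of an aryl triflate with tetrahydroxydiboron gives the free boronic acid directly, and the reacting carbon has two ortho hydrogens and only meta oxygen donors, so oxidative addition is easy and protodeboronation slow.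

Step 10
Reactants: 9 tetrachlorophthalimidyl ester of the dihydrobenzofuran-3-carboxylic acid; 14 unit-B C6 boronic acid
Product: 15 (2S,3S)-6-benzyloxy-3-[(2S,3S)-3-(3,5-dimethoxyphenyl)-4-methoxy-2-(4-methoxyphenyl)-2,3-dihydrobenzofuran-6-yl]-4-methoxy-2-(4-methoxyphenyl)-2,3-dihydrobenzofuran
Conditions: 14 (1.5–2 equiv, excess to be recovered), NiCl2·6H2O (20 mol %), bathophenanthroline (22 mol %), Et3N, 1,4-dioxane/DMF 10:1, 75 °C
Reagents that add atoms: none
Why: The same nickel-catalysed decarboxylative Suzuki-type arylation, rehearsed in step 6, joins C3 of unit A to the unhindered C6' of unit B, and capture of the planar C3 radical anti to the C2 aryl group sets C3 as trans, 3S, while the three existing stereocentres take no part.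

Step 11
Reactants: 15 A–B benzyl ether
Product: 16 (2S,3S)-3-[(2S,3S)-3-(3,5-dimethoxyphenyl)-4-methoxy-2-(4-methoxyphenyl)-2,3-dihydrobenzofuran-6-yl]-4-methoxy-2-(4-methoxyphenyl)-2,3-dihydrobenzofuran-6-ol
Conditions: H2 (1 atm), 10 % Pd/C, EtOAc/MeOH, rt, stopped at full conversion
Reagents that add atoms: none
Why: Catalytic hydrogenolysis of the aryl benzyl ether proceeds as in step 7 and is placed before the alkene is introduced.

Step 12
Reactants: 16 A–B C6 phenol
Product: 17 the C6 trifluoromethanesulfonate of 16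
Conditions: PhNTf2, Et3N, DMAP (cat.), CH2Cl2, rt
Reagents that add atoms: N-phenylbis(trifluoromethanesulfonimide), O=S(=O)(N(c1ccccc1)S(=O)(=O)C(F)(F)F)C(F)(F)F
Why: Phenol triflation as in step 8 acts on the only free hydroxyl group of the molecule.

Step 13
Reactants: 18 2,4-dimethoxybenzaldehyde
Product: 19 2,4-dimethoxystyrene
Conditions: MePPh3Br, KOt-Bu, THF, 0 °C to rt
Reagents that add atoms: methyltriphenylphosphonium bromide, C[P+](c1ccccc1)(c1ccccc1)c1ccccc1.[Br-]
Why: Wittig methylenation of an aromatic aldehyde with the non-stabilised ylide is a routine way to a styrene.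

Step 14
Reactants: 17 A–B C6 triflate; 19 2,4-dimethoxystyrene
Product: 20 octa-O-methyl ether of the target, (E)-alkene
Conditions: 19 (2 equiv), PdCl2(PPh3)2 (10 mol %), LiCl (3 equiv), Et3N, DMF, 100 °C, dark
Reagents that add atoms: none
Why: In this Mizoroki–Heck reaction of an aryl triflate, chloride turns the cationic aryl–palladium triflate into the neutral chloride complex so that the aryl group adds to the terminal carbon of the electron-rich styrene, and syn insertion followed by syn β-hydride elimination gives the E alkene.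

Step 15
Reactants: 20 octa-O-methyl ether of the target
Product: 22 target CNP0186204.1, via octakis(dibromoboryl) ether 21 (not isolated)
Conditions: BBr3 (excess), CH2Cl2, −78 °C to rt, dark; then MeOH/ice-water; reversed-phase chromatography
Reagents that add atoms: none
Why: In boron tribromide cleavage of aryl methyl ethers bromide attacks the methyl carbon of each boron-complexed ether, which is faster at low temperature than cleavage of the secondary ring C2–O bonds, so the four stereocentres and the E alkene should persist and hydrolysis of 21 should release the octaphenol.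

**Compound list**
1 | (2S)-naringenin | O=C1C[C@@H](c2ccc(O)cc2)Oc2cc(O)cc(O)c12 | starting material
2 | (2S)-7-benzyloxy-5-hydroxy-2-(4-hydroxyphenyl)chroman-4-one | O=C1C[C@@H](c2ccc(O)cc2)Oc2cc(OCc3ccccc3)cc(O)c12 | intermediate
3 | (2S)-7-benzyloxy-5-methoxy-2-(4-methoxyphenyl)chroman-4-one | COc1ccc([C@@H]2CC(=O)c3c(OC)cc(OCc4ccccc4)cc3O2)cc1 | intermediate
4 | (2S)-7-benzyloxy-4,5-dimethoxy-2-(4-methoxyphenyl)-2H-chromene | COc1ccc([C@@H]2C=C(OC)c3c(OC)cc(OCc4ccccc4)cc3O2)cc1 | intermediate
5 | 3-[acetoxy(phenyl)-λ3-iodanyl]-7-benzyloxy-4,4,5-trimethoxy-2-(4-methoxyphenyl)chromane, 2,3-trans, C2 arranged as in 3 | COc1ccc([C@@H]2[C@@H](I(OC(C)=O)c3ccccc3)C(OC)(OC)c3c(OC)cc(OCc4ccccc4)cc3O2)cc1 | intermediate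
6 | methyl (2S,3S)-6-benzyloxy-4-methoxy-2-(4-methoxyphenyl)-2,3-dihydrobenzofuran-3-carboxylate | COc1ccc([C@H]2Oc3cc(OCc4ccccc4)cc(OC)c3[C@@H]2C(=O)OC)cc1 | intermediate
7 | lithium (2S,3S)-6-benzyloxy-4-methoxy-2-(4-methoxyphenyl)-2,3-dihydrobenzofuran-3-carboxylate | COc1ccc([C@H]2Oc3cc(OCc4ccccc4)cc(OC)c3[C@@H]2C(=O)[O-])cc1.[Li+] | intermediate
8 | (2S,3S)-6-benzyloxy-4-methoxy-2-(4-methoxyphenyl)-2,3-dihydrobenzofuran-3-carboxylic acid | COc1ccc([C@H]2Oc3cc(OCc4ccccc4)cc(OC)c3[C@@H]2C(=O)O)cc1 | intermediate
9 | 4,5,6,7-tetrachloro-1,3-dioxoisoindolin-2-yl ester of 8 | COc1ccc([C@H]2Oc3cc(OCc4ccccc4)cc(OC)c3[C@@H]2C(=O)ON2C(=O)c3c(Cl)c(Cl)c(Cl)c(Cl)c3C2=O)cc1 | intermediate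
10 | 3,5-dimethoxyphenylboronic acid | COc1cc(cc(OC)c1)B(O)O | starting material
11 | (2S,3S)-6-benzyloxy-3-(3,5-dimethoxyphenyl)-4-methoxy-2-(4-methoxyphenyl)-2,3-dihydrobenzofuran | COc1ccc([C@H]2Oc3cc(OCc4ccccc4)cc(OC)c3[C@@H]2c2cc(OC)cc(OC)c2)cc1 | intermediate
12 | (2S,3S)-3-(3,5-dimethoxyphenyl)-4-methoxy-2-(4-methoxyphenyl)-2,3-dihydrobenzofuran-6-ol | COc1ccc([C@H]2Oc3cc(O)cc(OC)c3[C@@H]2c2cc(OC)cc(OC)c2)cc1 | intermediate
13 | C6 triflate of 12 | COc1ccc([C@H]2Oc3cc(OS(=O)(=O)C(F)(F)F)cc(OC)c3[C@@H]2c2cc(OC)cc(OC)c2)cc1 | intermediate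
14 | [(2S,3S)-3-(3,5-dimethoxyphenyl)-4-methoxy-2-(4-methoxyphenyl)-2,3-dihydrobenzofuran-6-yl]boronic acid | COc1ccc([C@H]2Oc3cc(B(O)O)cc(OC)c3[C@@H]2c2cc(OC)cc(OC)c2)cc1 | intermediate
15 | A–B benzyl ether, (2S,3S,2'S,3'S) | COc1ccc([C@H]2Oc3cc(OCc4ccccc4)cc(OC)c3[C@@H]2c2cc(OC)c3c(c2)O[C@H](c2ccc(OC)cc2)[C@H]3c2cc(OC)cc(OC)c2)cc1 | intermediate
16 | A–B C6 phenol, (2S,3S,2'S,3'S) | COc1ccc([C@H]2Oc3cc(O)cc(OC)c3[C@@H]2c2cc(OC)c3c(c2)O[C@H](c2ccc(OC)cc2)[C@H]3c2cc(OC)cc(OC)c2)cc1 | intermediate
17 | A–B C6 triflate, (2S,3S,2'S,3'S) | COc1ccc([C@H]2Oc3cc(OS(=O)(=O)C(F)(F)F)cc(OC)c3[C@@H]2c2cc(OC)c3c(c2)O[C@H](c2ccc(OC)cc2)[C@H]3c2cc(OC)cc(OC)c2)cc1 | intermediate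
18 | 2,4-dimethoxybenzaldehyde | COc1ccc(C=O)c(OC)c1 | starting material
19 | 2,4-dimethoxystyrene | C=Cc1ccc(OC)cc1OC | intermediate
20 | octa-O-methyl ether of the target, (2S,3S,2'S,3'S,E) | COc1ccc([C@H]2Oc3cc(/C=C/c4ccc(OC)cc4OC)cc(OC)c3[C@@H]2c2cc(OC)c3c(c2)O[C@H](c2ccc(OC)cc2)[C@H]3c2cc(OC)cc(OC)c2)cc1 | intermediate
21 | octakis(dibromoboryl) ether of the target (idealised form of the aryl borates before quench) | BrB(Br)Oc1ccc([C@H]2Oc3cc(/C=C/c4ccc(OB(Br)Br)cc4OB(Br)Br)cc(OB(Br)Br)c3[C@@H]2c2cc(OB(Br)Br)c3c(c2)O[C@H](c2ccc(OB(Br)Br)cc2)[C@H]3c2cc(OB(Br)Br)cc(OB(Br)Br)c2)cc1 | intermediate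
22 | (2S,3S)-6-[(E)-2-(2,4-dihydroxyphenyl)ethenyl]-3-[(2S,3S)-3-(3,5-dihydroxyphenyl)-4-hydroxy-2-(4-hydroxyphenyl)-2,3-dihydrobenzofuran-6-yl]-2-(4-hydroxyphenyl)-2,3-dihydrobenzofuran-4-ol | Oc1ccc([C@H]2Oc3cc(/C=C/c4ccc(O)cc4O)cc(O)c3[C@@H]2c2cc(O)c3c(c2)O[C@H](c2ccc(O)cc2)[C@H]3c2cc(O)cc(O)c2)cc1 | target

**Step count**
Total steps: 15. Longest linear sequence: 14 (steps 1–12, 14, 15).

**Steps most likely to fail**

Step 3 (key step).
- Risk: the carbonyl group is a vinylogous carbonate flanked by the 5-methoxy group, so enol ether formation may lag.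
  - The oxidant, or the dialkoxycarbenium ion from the orthoformate, could then attack the free C6/C8 positions.
  - Dehydrogenation or the C2-aryl shift could take over.
  - Prolonged acid could ionise the C2–O1 bond and erode the enantiomeric purity.
- Fallback: it sets out from 3 and returns at 6, reaching the same C4a-to-C3 shift through a carbene instead of an iodine leaving group. The lithium enolate of 3 (LiHMDS, THF, −78 °C, kept cold so that O1 is not expelled) is acylated with 2,2,2-trifluoroethyl trifluoroacetate to the 3-trifluoroacetylflavanone F1. Detrifluoroacetylative diazo transfer (MsN3, Et3N, H2O, MeCN) gives the 3-diazoflavanone F2. Photolysis in methanol (Wolff rearrangement, favoured by the s-Z geometry locked in the ring) leads through the ring-contracted ketene F3 to the methyl ester. Any cis ester F4 formed on protonation is equilibrated with DBU to the trans ester 6.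

Step 10.
- Risk: the activated ester carries an acidic benzylic α-hydrogen and may be lost by amine-induced ketene formation and hydrolysis at 75 °C.
  - The stabilised, hindered C3 radical may dimerise or be oxidised before aryl–nickel captures it.
  - After capture it may lose a β-hydride with aromatisation to the benzofuran.
  - Transmetalation may be slow because the boronic acid cannot be used in large excess.
  - Facial selectivity may be lower than in step 6.
- Fallback: it sets out from triflate 13 and acid 8 and returns at 15. Palladium-catalysed triflate–bromide exchange (Pd2(dba)3, t-BuBrettPhos, KBr, KF, dioxane, heat) converts 13 into the unit-B aryl bromide F5. F5 then serves as the limiting electrophile in a photoredox/nickel dual-catalytic decarboxylative arylation of the free acid 8, used in excess (Ir[dF(CF3)ppy]2(dtbbpy)PF6, NiCl2·glyme, dtbbpy, Cs2CO3, DMF, blue light, rt). This reaction is known for arylacetic acids. The radical arises by oxidation of the carboxylate at room temperature, so no activated ester and no hot amine are involved.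

Step 15.
- Risk: eight ether cleavages need excess Lewis acid and time.
  - The hydrogen bromide formed may protonate the electron-rich stilbene, leading to cationic oligomerisation.
  - It may also ionise the 4-oxybenzylic C2–O1 and C2'–O1' bonds, leading to epimerisation or ring opening.
  - Incomplete cleavage would give mixtures that are hard to separate.
- Fallback: it sets out from triflate 17 and returns at 22, so that the stilbene never meets boron tribromide. BBr3 (CH2Cl2, −78 °C to rt; aryl triflates survive) gives the hexaphenol triflate F6, and Ac2O/pyridine gives the hexaacetate triflate F7. In parallel, purchased 2,4-dihydroxybenzaldehyde is methylenated with excess ylide to 4-vinylresorcinol F8 and acetylated at once to 2,4-diacetoxystyrene F9. Heck coupling of F7 with F9 under the conditions of step 14 gives the octaacetate F10. Mild methanolysis (K2CO3 cat., MeOH, 0 °C, argon, dark) then releases 22.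

**Further compounds**
F1 | step 3 | 7-benzyloxy-5-methoxy-2-(4-methoxyphenyl)-3-(trifluoroacetyl)chroman-4-one, C2 arranged as in 3, C3 enolisable | COc1ccc([C@@H]2C(C(=O)C(F)(F)F)C(=O)c3c(OC)cc(OCc4ccccc4)cc3O2)cc1
F2 | step 3 | 7-benzyloxy-3-diazo-5-methoxy-2-(4-methoxyphenyl)chroman-4-one, C2 arranged as in 3 | COc1ccc([C@@H]2C(=[N+]=[N-])C(=O)c3c(OC)cc(OCc4ccccc4)cc3O2)cc1
F3 | step 3 | [6-benzyloxy-4-methoxy-2-(4-methoxyphenyl)benzofuran-3(2H)-ylidene]methanone (ketene), C2 arranged as in 6 | COc1ccc([C@H]2Oc3cc(OCc4ccccc4)cc(OC)c3C2=C=O)cc1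
F4 | step 3 | methyl (2S,3R)-6-benzyloxy-4-methoxy-2-(4-methoxyphenyl)-2,3-dihydrobenzofuran-3-carboxylate (cis) | COc1ccc([C@H]2Oc3cc(OCc4ccccc4)cc(OC)c3[C@H]2C(=O)OC)cc1
F5 | step 10 | (2S,3S)-6-bromo-3-(3,5-dimethoxyphenyl)-4-methoxy-2-(4-methoxyphenyl)-2,3-dihydrobenzofuran | COc1ccc([C@H]2Oc3cc(Br)cc(OC)c3[C@@H]2c2cc(OC)cc(OC)c2)cc1
F6 | step 15 | hexaphenol C6 triflate, (2S,3S,2'S,3'S) | Oc1ccc([C@H]2Oc3cc(OS(=O)(=O)C(F)(F)F)cc(O)c3[C@@H]2c2cc(O)c3c(c2)O[C@H](c2ccc(O)cc2)[C@H]3c2cc(O)cc(O)c2)cc1
F7 | step 15 | hexaacetate C6 triflate, (2S,3S,2'S,3'S) | CC(=O)Oc1ccc([C@H]2Oc3cc(OS(=O)(=O)C(F)(F)F)cc(OC(C)=O)c3[C@@H]2c2cc(OC(C)=O)c3c(c2)O[C@H](c2ccc(OC(C)=O)cc2)[C@H]3c2cc(OC(C)=O)cc(OC(C)=O)c2)cc1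
F8 | step 15 | 4-vinylbenzene-1,3-diol | C=Cc1ccc(O)cc1O
F9 | step 15 | 2,4-diacetoxystyrene | C=Cc1ccc(OC(C)=O)cc1OC(C)=O
F10 | step 15 | octaacetate of the target, (2S,3S,2'S,3'S,E) | CC(=O)Oc1ccc([C@H]2Oc3cc(/C=C/c4ccc(OC(C)=O)cc4OC(C)=O)cc(OC(C)=O)c3[C@@H]2c2cc(OC(C)=O)c3c(c2)O[C@H](c2ccc(OC(C)=O)cc2)[C@H]3c2cc(OC(C)=O)cc(OC(C)=O)c2)cc1
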